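**Plan**
- Retrosynthesis: the O–CH bond of the peroxide is cut first (oxa-Michael of a tertiary hydroperoxide onto a butenolide), then the tertiary C–OOH bond (perhydrolysis of a trisubstituted epoxide). The lactone C–O bond is then traced back to a cyclobutanone (Baeyer–Villiger), whose CH2–C(=O) and CH(O)–C(quaternary) bonds are cut together.
- Enabling feature: the γ-lactone ring (O, C=O, CH2, CH–OO, C–CH3) is the Baeyer–Villiger image of a 3-alkoxycyclobutanone, i.e. of a ketene/enol-ether cycloadduct. The oxygen on the CH carbon sets the regiochemistry of that cycloaddition and later serves as the leaving group that unmasks the butenolide.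
- Forward order: the side chain and its (E)-alkene come from Grignard addition and Johnson–Claisen rearrangement; then the cyclobutanone (key step), the lactone ring by O-insertion, the butenolide, the epoxide and the hydroperoxide. The 1,2-dioxane ring closes last, and the leftover carbinol is removed by dehydration and diimide reduction.
- Stereochemistry: the quaternary lactone carbon comes from the auxiliary-controlled [2+2] and is retained through the Baeyer–Villiger step. The peroxide-bearing quaternary carbon comes from Shi epoxidation followed by invertive perhydrolysis. The CH–OO centre comes from the cis ring fusion enforced in the Michael closure.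

Key step: step 6

Remark: the sense of facial shielding in step 6 is taken from a stacking model of the s-trans enol ether; it decides only which enantiomer of the commercial auxiliary alcohol is used.

Step 1
Reactants: 1 10-phenyldecan-1-ol
Product: 2 10-phenyldecanal
Conditions: TEMPO (10 mol %), PhI(OAc)2, CH2Cl2, rt
Reagents that add atoms: none
Why: TEMPO/oxoammonium-catalysed oxidation of an unhindered primary alcohol with PhI(OAc)2 as terminal oxidant should stop cleanly at the aldehyde.

Step 2
Reactants: 2 10-phenyldecanal; 3 isopropenylmagnesium bromide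
Product: 4 2-methyl-12-phenyldodec-1-en-3-ol (racemic)
Conditions: CH2=C(CH3)MgBr, THF, −78 °C to 0 °C; then H2O
Reagents that add atoms: none
Why: Grignard 1,2-addition to an aldehyde; the carbinol centre may stay racemic because it becomes sp2 in step 3.

Step 3
Reactants: 4 2-methyl-12-phenyldodec-1-en-3-ol; 5 triethyl orthopropionate
Product: 6 ethyl (4E)-2,4-dimethyl-14-phenyltetradec-4-enoate (racemic at C-2)
Conditions: CH3CH2C(OEt)3 (excess), EtCO2H (cat.), 140 °C, removal of EtOH
Reagents that add atoms: none
Why: Johnson–Claisen rearrangement through a chair transition state with the 9-phenylnonyl group equatorial should give the (E)-trisubstituted alkene, and the new α-centre needs no control because it is flattened in the ketene of step 6.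

Step 4
Reactants: 6 ethyl (4E)-2,4-dimethyl-14-phenyltetradec-4-enoate
Product: 7 (4E)-2,4-dimethyl-14-phenyltetradec-4-enoic acid (racemic at C-2)
Conditions: LiOH, THF/CH3OH/H2O, rt; then aq. HCl
Reagents that add atoms: lithium hydroxide [Li+].[OH-]
Why: plain ester saponification, with no group in the molecule sensitive to aqueous base.

Step 5
Reactants: 8 (1R,2S)-2-phenylcyclohexan-1-ol; 9 vinyl acetate
Product: 10 (1R,2S)-2-phenylcyclohexyl vinyl ether
Conditions: [Ir(cod)Cl]2 (1 mol %), Na2CO3, toluene, 100 °C
Reagents that add atoms: none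
Why: iridium-catalysed transfer vinylation of a secondary alcohol by vinyl acetate makes the enol ether without touching the two stereocentres of the auxiliary.

Step 6
Reactants: 7 (4E)-2,4-dimethyl-14-phenyltetradec-4-enoic acid; 10 (1R,2S)-2-phenylcyclohexyl vinyl ether
Product: 13 (2R,3R)-2-methyl-2-[(2E)-2-methyl-12-phenyldodec-2-en-1-yl]-3-{[(1R,2S)-2-phenylcyclohexyl]oxy}cyclobutan-1-one, via acid chloride 11 (not isolated), via ketene 12 (not isolated)
Conditions: (COCl)2, DMF (cat.), CH2Cl2, 0 °C to rt, evaporate; then 10 (2.5 equiv), Et3N, toluene, 90 °C, slow addition of 11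
Reagents that add atoms: none
Why: Et3N dehydrochlorinates 11 to the methyl(alkyl)ketene 12, whose electrophilic central carbon (the future lactone C=O) is attacked by the unsubstituted CH2 terminus of the vinyl ether while the ketene terminus bonds to the oxygen-bearing carbon, in an asynchronous thermal [2+2] that makes the CH2–C(=O) bond and the CH(O)–C(quaternary) bond in one operation. The closest known reaction type is the cycloaddition of dialkylketenes and of dichloroketene with alkyl vinyl ethers to 3-alkoxycyclobutanones, including the diastereoselective additions to enol ethers of chiral secondary alcohols. The only ring closed is the cyclobutanone, by the intermolecular cycloaddition itself (suprafacial on the enol ether, antarafacial on the ketene C=C), with no tether involved. The alkoxy-bearing carbon is controlled by the auxiliary, whose phenyl ring is expected to stack over one face of the s-trans enol ether so that the ketene adds to the open face; the quaternary carbon follows from its neighbour because the larger ketene substituent (the chain CH2, not CH3) ends up cis to the alkoxy group, as is usual for unsymmetrical ketenes. The step needs regioselectivity (secured by the enol-ether polarity), chemoselectivity over the chain alkene (an isolated alkene is far less nucleophilic than the vinyl ether in excess, and its one-atom spacing from the ketene forbids an intramolecular addition) and diastereoselectivity, the weakest of the three. Minor diastereomers are to be removed by chromatography here, which is what secures the enantiopurity of the quaternary centre.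

Step 7
Reactants: 13 the cyclobutanone of step 6
Product: 14 (4R,5R)-5-methyl-5-[(2E)-2-methyl-12-phenyldodec-2-en-1-yl]-4-{[(1R,2S)-2-phenylcyclohexyl]oxy}oxolan-2-one
Conditions: 30% aq. H2O2, CF3CH2OH, 0 °C to rt
Reagents that add atoms: hydrogen peroxide OO
Why: strain-driven Baeyer–Villiger oxidation in which the quaternary carbon migrates in preference to CH2 and with retention, so the quaternary stereocentre becomes the lactone C–O carbon unchanged, while the isolated alkene should not be epoxidised by H2O2 without a peracid or metal.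

Step 8
Reactants: 14 the β-alkoxy lactone of step 7
Product: 15 (5R)-5-methyl-5-[(2E)-2-methyl-12-phenyldodec-2-en-1-yl]furan-2(5H)-one
Conditions: DBU, CH2Cl2, rt (auxiliary alcohol 8 recovered)
Reagents that add atoms: none
Why: E1cB elimination of the β-alkoxide from the lactone enolate gives the butenolide and returns the auxiliary, and the quaternary centre has no acidic hydrogen and cannot epimerise.

Step 9
Reactants: 15 the butenolide of step 8
Product: 16 (5R)-5-methyl-5-{[(2R,3R)-2-methyl-3-(9-phenylnonyl)oxiran-2-yl]methyl}furan-2(5H)-one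
Conditions: D-fructose-derived Shi ketone (30 mol %), Oxone (2KHSO5·KHSO4·K2SO4), K2CO3, Bu4NHSO4, CH3CN/dimethoxymethane/aq. buffer pH 10.5, 0 °C
Reagents that add atoms: potassium peroxymonosulfate [K+].[O-]S(=O)(=O)OO
Why: Shi asymmetric epoxidation of an (E)-trisubstituted alkene through the spiro dioxirane transition state should give the (R,R)-epoxide under reagent control, independent of the remote lactone centre, and the electron-poor butenolide alkene is not a substrate for the electrophilic dioxirane.

Step 10
Reactants: 16 the epoxide of step 9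
Product: 17 (5R)-5-[(2S,3R)-2-hydroperoxy-3-hydroxy-2-methyl-12-phenyldodecyl]-5-methylfuran-2(5H)-one
Conditions: anhydrous H2O2 in Et2O (excess), phosphomolybdic acid H3PMo12O40 (3 mol %), rt
Reagents that add atoms: hydrogen peroxide OO
Why: acid-catalysed perhydrolysis of a trisubstituted epoxide, in which H2O2 opens the activated ring at the tertiary carbon with inversion and so sets the peroxide-bearing quaternary centre from the epoxide configuration.

Step 11
Reactants: 17 the hydroperoxy alcohol of step 10
Product: 18 (3S,4aR,7aR)-3-[(1R)-1-hydroxy-10-phenyldecyl]-3,4a-dimethyltetrahydro-3H-furo[3,2-c][1,2]dioxin-6(4H)-one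
Conditions: Et2NH (cat.), CF3CH2OH, rt
Reagents that add atoms: none
Why: 6-exo-trig intramolecular oxa-Michael addition of the hydroperoxide to the butenolide, in which only the cis-fused bicycle can form so that the CH–OO centre is set by the adjacent quaternary carbon, and the hydroperoxide (α-effect, more acidic) should add much faster than the secondary alcohol.

Step 12
Reactants: 18 the hydroxy dioxane of step 11
Product: 19 (3S,4aR,7aR)-3,4a-dimethyl-3-[(1E)-10-phenyldec-1-en-1-yl]tetrahydro-3H-furo[3,2-c][1,2]dioxin-6(4H)-one (E shown; the alkene geometry is immaterial)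
Conditions: Martin sulfurane Ph2S[OC(CF3)2Ph]2, CH2Cl2, rt
Reagents that add atoms: none
Why: sulfurane-mediated dehydration by E2 elimination of the alkoxysulfonium intermediate, which can only take a hydrogen from the chain side because the other neighbour is quaternary, under neutral conditions that a dialkyl peroxide and a lactone should tolerate.

Step 13
Reactants: 19 the alkene of step 12
Product: 20 (3R,4aR,7aR)-3,4a-dimethyl-3-(10-phenyldecyl)tetrahydro-3H-furo[3,2-c][1,2]dioxin-6(4H)-one (target)
Conditions: KO2C–N=N–CO2K (excess), AcOH, CH3OH/CH2Cl2, 0 °C to rt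
Reagents that add atoms: none
Why: diimide reduction transfers H2 to the C=C in a concerted syn fashion and does not cleave O–O bonds or reduce lactones, so no stereocentre is touched.

**Compound list**
1 | 10-phenyldecan-1-ol | OCCCCCCCCCCc1ccccc1 | starting material
2 | 10-phenyldecanal | O=CCCCCCCCCCc1ccccc1 | intermediate
3 | isopropenylmagnesium bromide | CC(=C)[Mg]Br | starting material
4 | 2-methyl-12-phenyldodec-1-en-3-ol (racemic) | CC(=C)C(O)CCCCCCCCCc1ccccc1 | intermediate
5 | triethyl orthopropionate | CCC(OCC)(OCC)OCC | starting material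
6 | ethyl (4E)-2,4-dimethyl-14-phenyltetradec-4-enoate (racemic at C-2) | CCOC(=O)C(C)C/C(C)=C/CCCCCCCCCc1ccccc1 | intermediate
7 | (4E)-2,4-dimethyl-14-phenyltetradec-4-enoic acid (racemic at C-2) | OC(=O)C(C)C/C(C)=C/CCCCCCCCCc1ccccc1 | intermediate
8 | (1R,2S)-2-phenylcyclohexan-1-ol | O[C@@H]1CCCC[C@H]1c1ccccc1 | starting material
9 | vinyl acetate | C=COC(C)=O | starting material
10 | (1R,2S)-2-phenylcyclohexyl vinyl ether | C=CO[C@@H]1CCCC[C@H]1c1ccccc1 | intermediate
11 | (4E)-2,4-dimethyl-14-phenyltetradec-4-enoyl chloride | ClC(=O)C(C)C/C(C)=C/CCCCCCCCCc1ccccc1 | intermediate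
12 | (4E)-2,4-dimethyl-14-phenyltetradeca-1,4-dien-1-one (the ketene) | O=C=C(C)C/C(C)=C/CCCCCCCCCc1ccccc1 | intermediate
13 | (2R,3R)-2-methyl-2-[(2E)-2-methyl-12-phenyldodec-2-en-1-yl]-3-{[(1R,2S)-2-phenylcyclohexyl]oxy}cyclobutan-1-one | O=C1C[C@@H](O[C@@H]2CCCC[C@H]2c2ccccc2)[C@@]1(C)C/C(C)=C/CCCCCCCCCc1ccccc1 | intermediate
14 | (4R,5R)-5-methyl-5-[(2E)-2-methyl-12-phenyldodec-2-en-1-yl]-4-{[(1R,2S)-2-phenylcyclohexyl]oxy}oxolan-2-one | O=C1C[C@@H](O[C@@H]2CCCC[C@H]2c2ccccc2)[C@@](C)(C/C(C)=C/CCCCCCCCCc2ccccc2)O1 | intermediate
15 | (5R)-5-methyl-5-[(2E)-2-methyl-12-phenyldodec-2-en-1-yl]furan-2(5H)-one | O=C1C=C[C@@](C)(C/C(C)=C/CCCCCCCCCc2ccccc2)O1 | intermediate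
16 | (5R)-5-methyl-5-{[(2R,3R)-2-methyl-3-(9-phenylnonyl)oxiran-2-yl]methyl}furan-2(5H)-one | O=C1C=C[C@@](C)(C[C@@]2(C)O[C@@H]2CCCCCCCCCc2ccccc2)O1 | intermediate
17 | (5R)-5-[(2S,3R)-2-hydroperoxy-3-hydroxy-2-methyl-12-phenyldodecyl]-5-methylfuran-2(5H)-one | O=C1C=C[C@@](C)(C[C@](C)(OO)[C@H](O)CCCCCCCCCc2ccccc2)O1 | intermediate
18 | (3S,4aR,7aR)-3-[(1R)-1-hydroxy-10-phenyldecyl]-3,4a-dimethyltetrahydro-3H-furo[3,2-c][1,2]dioxin-6(4H)-one | C[C@@]1([C@H](O)CCCCCCCCCc2ccccc2)C[C@@]2(C)OC(=O)C[C@H]2OO1 | intermediate
19 | (3S,4aR,7aR)-3,4a-dimethyl-3-[(1E)-10-phenyldec-1-en-1-yl]tetrahydro-3H-furo[3,2-c][1,2]dioxin-6(4H)-one | C[C@@]1(/C=C/CCCCCCCCc2ccccc2)C[C@@]2(C)OC(=O)C[C@H]2OO1 | intermediate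
20 | (3R,4aR,7aR)-3,4a-dimethyl-3-(10-phenyldecyl)tetrahydro-3H-furo[3,2-c][1,2]dioxin-6(4H)-one | C[C@@]1(CCCCCCCCCCc2ccccc2)C[C@@]2(C)OC(=O)C[C@H]2OO1 | target

**Step count**
Total steps: 13. Longest linear sequence: 12 (steps 1–4 and 6–13; step 5 is a one-step side branch).

**Steps most likely to fail**

1. Step 6. What may go wrong: erosion of stereocontrol, through a weak facial bias of the auxiliary toward a dialkylketene or a poor cis/trans preference between CH3 and the chain CH2, together with ketene dimerisation. If only the facial sense is reversed, the (1S,2R) alcohol is used instead. The fallback builds the quaternary carbinol centre by Seebach self-regeneration of stereocentres instead of a cycloaddition; it sets out from 4 and comes back at 15. Allylic alcohol 4 is treated with PBr3 (Et2O, 0 °C), which brings about allylic transposition to (2E)-1-bromo-2-methyl-12-phenyldodec-2-ene F1. The lithium enolate (LiN(iPr)2, THF, −78 °C) of commercial (2S,5S)-2-tert-butyl-5-methyl-1,3-dioxolan-4-one is alkylated with F1 anti to the tert-butyl group, which should give (2S,5R)-2-tert-butyl-5-methyl-5-[(2E)-2-methyl-12-phenyldodec-2-en-1-yl]-1,3-dioxolan-4-one F2. Reduction with iBu2AlH (CH2Cl2, −78 °C) gives the lactol (2S,5R)-2-tert-butyl-5-methyl-5-[(2E)-2-methyl-12-phenyldodec-2-en-1-yl]-1,3-dioxolan-4-ol F3. Still–Gennari olefination of F3 in its open form ((CF3CH2O)2P(O)CH2CO2CH3, KN(SiMe3)2, 18-crown-6, THF, −78 °C), with loss of pivalaldehyde, gives methyl (2Z,4R,6E)-4-hydroxy-4,6-dimethyl-16-phenylhexadeca-2,6-dienoate F4, which lactonises to 15.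

2. Step 12. What may go wrong: fragmentation or rearrangement started by the peroxide oxygen next to the activated carbinol, or failure of the hindered alcohol to be activated at all. The fallback never creates the carbinol; it sets out from 15 and comes back at 19. Singlet-oxygen ene reaction of 15 (O2, tetraphenylporphyrin, hν, CH2Cl2, 0 °C) should give, beside regioisomers, the tertiary allylic hydroperoxide (5R)-5-[(3E)-2-hydroperoxy-2-methyl-12-phenyldodec-3-en-1-yl]-5-methylfuran-2(5H)-one F7. Et2NH in CF3CH2OH closes this to 19 and its epimer at the peroxide-bearing quaternary carbon, which are separated by chromatography. Control of that centre is given up.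

3. Step 10. What may go wrong: loss of regio- or stereospecificity in the epoxide opening (SN1 scrambling at the tertiary carbon, rearrangement of the epoxide to a ketone) or acid-induced decay of the tertiary hydroperoxide. The fallback replaces the ionic opening by a radical hydroperoxidation; it sets out from 15 and comes back at 20, bypassing steps 9–13. Mukaiyama–Isayama peroxidation of 15 (Co(thd)2 cat., O2, Et3SiH, ClCH2CH2Cl, rt) should give (5R)-5-methyl-5-{2-methyl-12-phenyl-2-[(triethylsilyl)peroxy]dodecyl}furan-2(5H)-one F5 as both epimers. Aqueous HCl in THF frees (5R)-5-(2-hydroperoxy-2-methyl-12-phenyldodecyl)-5-methylfuran-2(5H)-one F6. Et2NH in CF3CH2OH closes this to 20 and its epimer at the peroxide-bearing quaternary carbon, which are separated by chromatography.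

Further compounds
F1 | step 6 | (2E)-1-bromo-2-methyl-12-phenyldodec-2-ene | BrC/C(C)=C/CCCCCCCCCc1ccccc1
F2 | step 6 | (2S,5R)-2-tert-butyl-5-methyl-5-[(2E)-2-methyl-12-phenyldodec-2-en-1-yl]-1,3-dioxolan-4-one | CC(C)(C)[C@@H]1OC(=O)[C@@](C)(C/C(C)=C/CCCCCCCCCc2ccccc2)O1
F3 | step 6 | (2S,5R)-2-tert-butyl-5-methyl-5-[(2E)-2-methyl-12-phenyldodec-2-en-1-yl]-1,3-dioxolan-4-ol (anomer mixture) | CC(C)(C)[C@@H]1OC(O)[C@@](C)(C/C(C)=C/CCCCCCCCCc2ccccc2)O1
F4 | step 6 | methyl (2Z,4R,6E)-4-hydroxy-4,6-dimethyl-16-phenylhexadeca-2,6-dienoate | COC(=O)/C=C\[C@](C)(O)C/C(C)=C/CCCCCCCCCc1ccccc1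
F5 | step 10 | (5R)-5-methyl-5-{2-methyl-12-phenyl-2-[(triethylsilyl)peroxy]dodecyl}furan-2(5H)-one (both epimers) | O=C1C=C[C@@](C)(CC(C)(OO[Si](CC)(CC)CC)CCCCCCCCCCc2ccccc2)O1
F6 | step 10 | (5R)-5-(2-hydroperoxy-2-methyl-12-phenyldodecyl)-5-methylfuran-2(5H)-one (both epimers) | O=C1C=C[C@@](C)(CC(C)(OO)CCCCCCCCCCc2ccccc2)O1
F7 | step 12 | (5R)-5-[(3E)-2-hydroperoxy-2-methyl-12-phenyldodec-3-en-1-yl]-5-methylfuran-2(5H)-one (both epimers) | O=C1C=C[C@@](C)(CC(C)(OO)/C=C/CCCCCCCCc2ccccc2)O1
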